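Start from the amounts. In the amber flask, starting material reads 0.8% at 30.0 h, yet target climbs from 54.0% to 61.2% at 120 h, so target comes through something unseen. The blue run, ahead of amber at 10.0 h (44.8% against 27.1%), stops at much the same height, 60.2%.

| flask | starting material | free catalyst | temperature | remark | time |
|---|---|---|---|---|---|
| amber | 0.25 M | 0.25 mM | 20 °C | the very flask that is asked about, followed so far |  |
| blue | 0.25 M | 0.25 mM | 26 °C | run made earlier |  |
| flask | 0.25 M | 0.25 mM | 20 °C |  | 5.0 d |

- amber (time / h: target / %, starting material / %): 10.0: 27.1, 4.9; 30.0: 54.0, 0.8; 60.0: 59.1, 0.1; 96.0: 60.7, 0; 120: 61.2, 1.2
- blue (time / h: target / %, starting material / %): 10.0: 44.8, 0; 30.0: 57.3, 0; 60.0: 59.5, 0; 96.0: 60.0, 0; 120: 60.2, 0.4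

(scatter of a reading: 1 percentage point)

- ash: at 5.0 d add free catalyst, 100% of the amount charged, then wait 2.5 d
- elm: at 5.0 d raise the temperature by 25 K, then wait 2.5 d
- maple: change nothing and wait 2.5 d more
- oak: at 5.0 d take out 90% of the target then present, then wait 2.5 d

* target, in percent of the starting material first charged, at 5.0 d
* the option that brings most further target ("none" if no option brings more than 2 percentage points) (ash / elm / maple / oak / none)
* target present, with what was taken out counted in, in percent of the starting material first charged, after maple
* target present, with what was taken out counted in, in percent of the starting material first charged, after oak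

- removed target is counted in
- the numbers in the tables scatter by 1 percentage point (one standard deviation)
- additions bring no volume worth counting

Here is my own reckoning. Suppose free catalyst turns an intermediate into target, while target destroys free catalyst, both rates being first order in free catalyst. Divide one rate by the other and time and free catalyst drop out: each bit of target costs catalyst in proportion to target over intermediate. Integrate that, writing P for target and S for the share of the charge that ever becomes intermediate. The catalyst budget (a turnover limit), proportional to the catalyst spent, is S ln(S/(S−P)) − P, and I take the charge as spent once target levels off. The readings don't give S, but this expression is smallest at S equal to the whole charge, and counting S as present from the start understates the cost of the early target, so the result stays a floor. That gives 33.5% of the charge, the budget floor.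

Ash doubles the budget, and with target held fixed it shrinks the leftover intermediate by exp(−budget/P). From above, the gain is crudely the 38.8% that isn't target, and the budget tightens this to 16 percentage points. From below, the gain is none if no intermediate is left, and my hand gets no further.

The forecast gives 61%, 61.3% after maple and 80% after oak, and picks oak, holding that “extra catalyst, heat or waiting gain almost nothing”. That places ash at the bottom of my bracket.

The flask gives 60.4%, with 60.4% after maple and 60.4% after oak, and ash is best at 5.3 points, inside the bracket, while oak brings 0.057 points.

    starting material → uncatalysed product (k = 0.0960 h⁻¹, Ea = 100 kJ mol⁻¹)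
    starting material + free catalyst ⇌ idle complex, settled at all times (K = 1.50 L mol⁻¹, ΔH = −53.0 kJ mol⁻¹)
    free catalyst + intermediate → free catalyst + target (k = 380 L mol⁻¹ h⁻¹, Ea = 58.0 kJ mol⁻¹)
    starting material → intermediate (k = 0.200 h⁻¹, Ea = 99.0 kJ mol⁻¹)
    free catalyst + target → spent catalyst (k = 0.400 L mol⁻¹ h⁻¹, Ea = 64.0 kJ mol⁻¹)
    (constants at 20 °C)

At 120 h the flask holds free catalyst 0.169% and spent catalyst 99.8% of the catalyst charged, and intermediate 7.08% of the starting material charged. With that intermediate the budget is 91.7%, above the floor, and the ash formula gives 5.5 points. In the neighbouring flask charged with 1.0 × 10⁻⁴ M free catalyst, target 48.6% and intermediate 19.0% give a budget of 37.2%, which is 0.406 of this flask's, against a catalyst ratio of 0.400.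

Readings and results were generated by integration from invented constants; scatter was added.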